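The readings were generated by integration with constants of no real substance; noise was put on by code.

**The runs.** The constants were hidden from me, so I read what I could from two earlier runs.

| flask | starting material | second substrate | precatalyst | remark | time |
|---|---|---|---|---|---|
| beta | 0.50 M | 0.50 M | 0.72 mM | run made earlier |  |
| gamma | 0.50 M | 0.50 M | 2.7 mM | run made earlier |  |
| Friday's | 0.50 M | 0.500 M | 1.0 mM |  | 30 h |
| Saturday's | 0.50 M | 0.500 M | 2.0 mM |  | 30 h |
| Sunday's | 0.50 M | 0.500 M | 4.0 mM |  | 30 h |

| run | time / h | target / % | catalyst intermediate A / % | starting material / % |
|---|---|---|---|---|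
| beta | 1.50 | 3.0 | 0 | 96.4 |
| beta | 3.00 | 7.5 | 0.9 | 90.9 |
| beta | 6.00 | 17.0 | 0 | 82.6 |
| beta | 12.0 | 26.6 | 0.2 | 73.7 |
| beta | 20.0 | 31.1 | 0.5 | 66.7 |
| gamma | 4.00 | 37.5 | 0.3 | 62.2 |
| gamma | 8.00 | 63.0 | 0 | 36.4 |
| gamma | 12.0 | 75.9 | 0.3 | 23.5 |
| gamma | 15.0 | 80.9 | 0.5 | 19.3 |
| gamma | 20.0 | 88.0 | 0 | 13.2 |

(readings scatter by 0.5 percentage points)

- the analysis behind the earlier runs scatters by 0.5 percentage points, standard deviation

- which of these there is most of at the end, counted by the starting material in it, Friday's (target / starting material / catalyst intermediate A)
- which of these there is most of at the end, counted by the starting material in it, Saturday's (target / starting material / catalyst intermediate A)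
- which of these there is most of at the end, counted by the starting material in it, Sunday's (target / starting material / catalyst intermediate A)
- amount of the one of these that there is most of at the end, in percent of the starting material charged, Friday's
- amount of the one of these that there is most of at the end, in percent of the starting material charged, Saturday's
- amount of the one of these that there is most of at the end, in percent of the starting material charged, Sunday's

**Fraction left.** I worked with the logarithm of the fraction of starting material left: for a step first order in starting material, its hourly fall, the pace, measures working catalyst. Beta gave 0.0153 h⁻¹ from 6.00 h to 20.0 h, and gamma gave 0.0845 h⁻¹ from 8.00 h to 20.0 h. That is 5.54 times the pace on 3.75 times the precatalyst, a larger ratio. Catalyst dying by the clock gives equal ratios over such similar hours, so I let it die with conversion.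

**Catalyst price.** I wrote pace = k(c − bx), with c the charge of precatalyst and x the fraction converted. Mean conversions of 24.0% and 75.5% solve to b = 2.23 mM. This is the catalyst price, the precatalyst lost per whole charge of starting material converted, a turnover number upside down. Then k is 83.2 M⁻¹ h⁻¹.

**Committed numbers.** The ceiling a = c/b is the share of the charge that the catalyst can pay for. Integrating gives x = a(1 − E)/(1 − aE), with E = exp(−k(b − c)t). At 30 h I got target 43.7% on Friday's, so starting material leads there. Saturday's gave 79.1% and Sunday's 99.5%.

**Weak link.** The price comes from paces in two runs, and each reading behind those paces scatters by 0.5 percentage points. I reforged it from the last 8.00 h of both runs: pace ratio 5.78, price 1.72 mM, k 56.0 M⁻¹ h⁻¹. Friday's target then reads 49.3%, and starting material still leads.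

**The forecast.** It found “deactivation tied to turnover rather than to time” and put target ahead in each flask: 52%, 83%, 98.5%. On Friday's that differs from my reckoning.

**At rest?** Friday's ended with 53.1% starting material against 46.7% target; target reached 81.8% on Saturday's and 99.2% on Sunday's.

    starting material + free catalyst ⇌ catalyst intermediate A (K = 0.830 M⁻¹, k = 180 M⁻¹ h⁻¹)
    catalyst intermediate A → free catalyst + target (k = 210 h⁻¹)
    second substrate + free catalyst ⇌ catalyst intermediate B (K = 1.30 M⁻¹, k = 200 M⁻¹ h⁻¹)
    catalyst intermediate B → free catalyst + second product (k = 37.0 h⁻¹)
    catalyst intermediate A → spent catalyst (k = 0.850 h⁻¹)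
    precatalyst → free catalyst (k = 0.940 h⁻¹)
    2 second substrate → self-condensation product (k = 4.20 M⁻¹ h⁻¹)

My two prices give each flask two reckoned ceilings. Friday's held 4.95% free catalyst at the end, and ten times the time moved its target from 46.7% to 49.4%, between its ceilings of 44.8% and 58.0%. A neighbour, Saturday's flask with 0.500 mM precatalyst, stood at 24.0% target with 97.1% spent catalyst, between its ceilings of 22.4% and 29.1%. Sunday's lower ceiling of 179% exceeds the charge, and ten times the time moved its target from 99.2% to 99.6%. Saturday's still held 16.5% free catalyst at the end, and ten times the time took its target from 81.8% to 97.3%, between its ceilings of 89.7% and 116%.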